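The easy step is to lay a ruler on Tuesday's isomer of the product. The line through its first two readings meets zero at 0.0932 d, and I call that time the isomer's lag, the delay before isomer is made at full pace. The same ruler on Tuesday's target meets zero at −0.0780 d, before the start, so target shows no delay in those readings.

| setting | Tuesday's | Friday's | Thursday's | flask |
|---|---|---|---|---|
| solid substrate | 0.020 M | 0.020 M | 0.010 M | 0.020 M |
| partner | 0.030 M | 0.045 M | 0.060 M | 0.0600 M |
| remark | run made earlier | run made earlier | run made earlier |  |
| time |  |  |  | 2.0 d |

- Tuesday's (time / d: isomer of the product / %, target / %): 0.208: 12.3, 5.2; 0.417: 34.7, 9.0; 1.04: 68.6, 10.5; 2.50: 75.7, 5.8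
- Friday's (time / d: isomer of the product / %, target / %): 0.625: 60.8, 12.1; 1.25: 71.3, 4.0; 1.67: 72.4, 3.1; 2.50: 71.7, 2.3
- Thursday's (time / d: isomer of the product / %, target / %): 0.208: 34.0, 12.9; 0.417: 65.1, 10.2; 1.04: 69.2, 3.0; 2.50: 67.6, 0

(standard deviation of a reading: 1 percentage point)

1. share of isomer of the product in isomer of the product plus target at 80 min
2. share of isomer of the product in isomer of the product plus target at 8.0 h
3. share of isomer of the product in isomer of the product plus target at 2.0 d
4. which of isomer of the product and target there is more of at 2.0 d

- at the start none of the solid substrate is in solution
- a reading or a percentage of target counts all its forms, free or not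

The flask's early time 80 min lies inside the lag. I assume the lag holds at this flask's [partner], so isomer there still grows as the square of time while target grows in proportion to it. Isomer over target is then the selectivity factor times the time over 2 lags. For that factor I take Thursday's last reading, at the same [partner]: isomer 67.6 %, the rest counted as having gone through target, which gives 2.09. My ratio at 80 min is 0.623, a share of 38.3 %.

Your forecast says 70 %, which is more than mine, then 77 % and 96.5 %, with isomer of the product ahead, on the ground that “The isomer plateaus once the solid is used up, while the target keeps falling”. The middle time 8.0 h is longer than the lag, so I keep your later numbers.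

The flask gives 51.3 %, 77.7 % and 99.6 %, with isomer of the product ahead. At 80 min the forecast stands 19 percentage points high and my reckoning 13 points low. Isomer and target stand level at 1.24 % each after 0.0521 d. The lag puts that moment at 0.0894 d, later than the flask does; that lag was read on Tuesday's run, at half this flask's [partner].

    starting material ⇌ other conformer (K = 1.80, k = 0.0179 min⁻¹)
    starting material + partner → target (k = 0.0811 M⁻¹ min⁻¹)
    partner + other conformer → isomer of the product (k = 0.222 M⁻¹ min⁻¹)
    crystals ⇌ target, rate k4*(cs4 - [target]) while solid is left; crystals form when [target] > cs4 (solubility = 7.20 mM, k = 0.711 min⁻¹)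
    partner + target → over-reaction product (k = 0.0570 M⁻¹ min⁻¹)
    solid substrate ⇌ starting material, rate k6*(cs6 - [starting material]) while solid is left; crystals form when [starting material] > cs6 (solubility = 8.30 mM, k = 0.00403 min⁻¹)

Take the neighbour flask with 0.0080 M of solid substrate. The reckoning holds no solid charge, so the lag stays 0.0932 d and it gives 38.3 % again, the same as for the first flask. The computed share in that neighbour flask is 51.3 %, against 51.3 % in the first flask.

All runs come from a simulation for an exercise, noise included.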